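**Retrosynthetic overview**
- The C8 hydroperoxide and the E-C6=C7 alkene come last, from a Schenck ene reaction (singlet oxygen, visible light) on the 7E-alkene of the 11,12-epoxy lactone.
- The 11,12-epoxide comes from a bromide-mediated electrochemical epoxidation of the macrocyclic 7E,11E-diene, in which the C4 hydroxyl masks C7=C8 as a transient bromoether (proposed new step).
- The 14-membered carbocycle is closed at C10–C11 by a B-alkyl Suzuki–Miyaura macrocyclisation of a dienyl / vinyl iodide seco compound.
- C4–C5 is made by Felkin–Anh addition of a C7 dienyl Grignard reagent to a 6-acetyl δ-lactone, whose C3 and C15 are equilibrated against C1.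
- The lactone core and the E-C11=C12 vinyl iodide come from (R)-(+)-limonene (1). Ring order: δ-lactone, then 14-membered ring, then oxirane.

Assumption: positions are given in cembrane numbering (C1 = ring CH carrying C15; C3 = lactone O–CH; C4 = tertiary carbinol; C8 = hydroperoxide carbon; C11/C12 = epoxide; C16 = lactone carbonyl), and the facial sense of the two late oxidations (steps 11 and 12) is taken to follow substrate control as stated there.

**Step 1**
Reactants: 1 (R)-(+)-limonene
Product: 2 (5R)-7,7-dimethoxy-5-(prop-1-en-2-yl)heptan-2-one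
Conditions: O3 (1.0 equiv, Sudan red 7B end point), CH2Cl2/MeOH 5:1, −78 °C; TsOH·H2O (10 mol%), −78 °C → rt; NaHCO3, Me2S, rt
Reagents that add atoms: ozone, [O-][O+]=O; methanol, CO
Why: Ozonolysis with Schreiber-type work-up: ozone attacks the electron-rich trisubstituted ring alkene much faster than the isopropenyl group, the carbonyl oxide is trapped at the ketone carbon, the aldehyde is acetalised and Me2S then frees the ketone, so the two termini are differentiated in one operation and the limonene stereocentre (C1) is untouched.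

**Step 2**
Reactants: 2 (5R)-7,7-dimethoxy-5-(prop-1-en-2-yl)heptan-2-one
Product: 4 (5R)-7,7-dimethoxy-5-(prop-1-en-2-yl)hept-1-yne, via enol phosphate 3 (not isolated)
Conditions: LiN(iPr)2 (1.05 equiv), THF, −78 °C; ClP(O)(OEt)2; then LiN(iPr)2 (2.3 equiv), −78 → 0 °C; H2O
Reagents that add atoms: none
Why: Negishi alkyne synthesis: kinetic deprotonation on the CH3 side of the methyl ketone, O-phosphorylation and base-induced loss of diethyl phosphate give the terminal alkyne, the old methyl carbon becoming C11.

**Step 3**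
Reactants: 4 (5R)-7,7-dimethoxy-5-(prop-1-en-2-yl)hept-1-yne
Product: 6 (1E,5R)-1-iodo-7,7-dimethoxy-2-methyl-5-(prop-1-en-2-yl)hept-1-ene, via alkenylalane 5 (not isolated)
Conditions: AlMe3 (3 equiv), Cp2ZrCl2 (25 mol%), H2O (1.5 equiv), CH2Cl2, −20 °C; then I2, THF, −20 → 0 °C
Reagents that add atoms: trimethylaluminium, C[Al](C)C; iodine, II
Why: Negishi zirconium-catalysed syn-methylalumination puts the methyl (C20) on the internal carbon and aluminium on the terminus, and iodinolysis with retention gives the E-trisubstituted vinyl iodide (C11=C12) while the isolated alkene is inert; the short, cold, water-accelerated protocol is chosen to spare the acetal.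

**Step 4**
Reactants: 6 (1E,5R)-1-iodo-7,7-dimethoxy-2-methyl-5-(prop-1-en-2-yl)hept-1-ene
Product: 8 (2RS,3R,6E)-3-(2,2-dimethoxyethyl)-7-iodo-2,6-dimethylhept-6-en-1-ol, via alkylborane 7 (not isolated)
Conditions: 9-BBN (1.3 equiv), THF, 0 °C → rt; then 3 M NaOH, 30% H2O2, 0 °C
Reagents that add atoms: hydrogen peroxide, OO
Why: Brown hydroboration–oxidation: 9-BBN adds anti-Markovnikov to the unhindered 1,1-disubstituted isopropenyl group and not to the trisubstituted vinyl iodide; the new C15 centre forms as a mixture that is corrected in step 6.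

**Step 5**
Reactants: 8 (2RS,3R,6E)-3-(2,2-dimethoxyethyl)-7-iodo-2,6-dimethylhept-6-en-1-ol
Product: 10 (2RS,3R,6E)-7-iodo-2,6-dimethyl-3-(2-oxoethyl)hept-6-enoic acid (held as its cyclic 6-hydroxy-lactone pseudo-acid), via acid acetal 9 (not isolated)
Conditions: TEMPO (10 mol%), NaOCl (5 mol%), NaClO2 (2 equiv), MeCN/phosphate buffer pH 6.7, 35 °C; Na2SO3; then 1 M HCl, THF, rt
Reagents that add atoms: sodium chlorite, [Na+].[O-]Cl=O; water, O
Why: TEMPO/chlorite oxidation at buffered pH takes the primary alcohol to the acid (C16) without touching the acetal or the vinyl iodide, and aqueous acid then hydrolyses the acetal to the C3 aldehyde.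

**Step 6**
Reactants: 10 (2RS,3R,6E)-7-iodo-2,6-dimethyl-3-(2-oxoethyl)hept-6-enoic acid
Product: 13 (3S,4R,6R)-6-acetyl-4-[(3E)-4-iodo-3-methylbut-3-en-1-yl]-3-methyloxan-2-one, via enol ether adduct 11 (not isolated), via lactone epimer mixture 12 (not isolated)
Conditions: ethyl vinyl ether, t-BuLi, THF, −78 → 0 °C (gives 1-ethoxyvinyllithium, 2.6 equiv); add 10, −78 °C; 2 M HCl, THF, rt; then DBU (0.3 equiv), toluene, 60 °C
Reagents that add atoms: 1-ethoxyvinyllithium, [Li]C(=C)OCC; water, O
Why: Acyl-anion addition to the aldehyde, acidic enol-ether hydrolysis and δ-lactonisation give the 6-acetyl lactone, and base equilibration of the two enolisable centres (C3 next to the ketone, C15 next to the lactone carbonyl) funnels the mixture to the all-equatorial isomer, so C3 (R) and C15 (S) are set by thermodynamic control from C1.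

**Step 7**
Reactants: 14 5-bromo-2-methylpent-2-ene
Product: 16 (2E)-5-bromo-2-methylpent-2-enal, via allylic alcohol 15 (not isolated)
Conditions: SeO2 (1.2 equiv), 1,4-dioxane/H2O 30:1, 80 °C
Reagents that add atoms: selenium dioxide, O=[Se]=O
Why: Selenium dioxide allylic oxidation (ene reaction, then 2,3-sigmatropic shift) attacks only the E-methyl group and runs on to the E-enal, which fixes the later C7=C8 geometry.

**Step 8**
Reactants: 16 (2E)-5-bromo-2-methylpent-2-enal
Product: 17 (3E)-6-bromo-3-methylhexa-1,3-diene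
Conditions: Ph3PCH3Br, KN(SiMe3)2, THF, 0 °C; then 16, −78 → 0 °C
Reagents that add atoms: methyltriphenylphosphonium bromide, C[P+](c1ccccc1)(c1ccccc1)c1ccccc1.[Br-]
Why: Wittig methylenation of the enal adds C10 as a terminal vinyl group without changing the alkene geometry or the primary bromide.

**Step 9**
Reactants: 13 (3S,4R,6R)-6-acetyl-4-[(3E)-4-iodo-3-methylbut-3-en-1-yl]-3-methyloxan-2-one; 17 (3E)-6-bromo-3-methylhexa-1,3-diene
Product: 19 (3S,4R,6R)-6-[(2S,5E)-2-hydroxy-6-methylocta-5,7-dien-2-yl]-4-[(3E)-4-iodo-3-methylbut-3-en-1-yl]-3-methyloxan-2-one, via Grignard reagent 18 (not isolated)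
Conditions: 17, Mg, THF, rt; CeCl3 (1.5 equiv), THF, −78 °C; then 13, −78 °C; aq NH4Cl
Reagents that add atoms: none
Why: Cerium-mediated Grignard 1,2-addition is selective for the ketone over the lactone and follows the polar Felkin–Anh (Cornforth) model for an α-acyloxy ketone, the nucleophile entering anti to the ring C3–O bond past the C3 hydrogen, which gives the 4S tertiary alcohol.

**Step 10**
Reactants: 19 (3S,4R,6R)-6-[(2S,5E)-2-hydroxy-6-methylocta-5,7-dien-2-yl]-4-[(3E)-4-iodo-3-methylbut-3-en-1-yl]-3-methyloxan-2-one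
Product: 21 (1R,3R,4S,7E,11E,15S)-4-hydroxycembra-7,11-dien-16,3-olide, via alkylborane 20 (not isolated)
Conditions: 9-BBN (2.5 equiv), THF, 0 °C → rt; then slow addition to PdCl2(dppf) (15 mol%), AsPh3 (30 mol%), Cs2CO3 (3 equiv), DMF/THF/H2O, 50 °C, 1 mM; dilute HCl work-up
Reagents that add atoms: none
Why: B-alkyl Suzuki–Miyaura macrocyclisation: 9-BBN adds anti-Markovnikov only to the terminal vinyl of the diene (boron on C10), and intramolecular sp3–sp2 coupling with the E-vinyl iodide at high dilution closes the 14-membered ring at C10–C11 with both alkene geometries retained.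

**Step 11**
Reactants: 21 (1R,3R,4S,7E,11E,15S)-4-hydroxycembra-7,11-dien-16,3-olide
Product: 24 (1R,3R,4S,7E,11S,12S,15S)-11,12-epoxy-4-hydroxycembr-7-en-16,3-olide, via dibromide 22 (not isolated), via epoxy bromoether 23 (not isolated)
Conditions: undivided cell, graphite anode, Pt cathode, NaBr (1.5 equiv), MeCN/H2O 4:1, constant current 5 mA cm−2, 4.5 F mol−1, 0 °C → rt; then Zn dust, EtOH, 40 °C
Reagents that add atoms: water, O
Why: Proposed new method: in a bromide-mediated paired electrolysis the anodically formed Br+ is captured at C7=C8 by the neighbouring C4 hydroxyl to give a cyclic bromoether, which masks that alkene without a separate step, while the bromonium ion of the remote C11=C12 is opened anti by water at the tertiary C12; cathodically formed hydroxide then closes the bromohydrin to the trans-epoxide with inversion at C11, and zinc regenerates the 7E-alkene and the C4 hydroxyl by Boord-type elimination; the face is set by the lactone- and ether-bridged ring (Br+ on the exposed face, oxygen on the other, expected to give 11S,12S, not verifiable in advance); the closest known reactions are halide-mediated electrochemical epoxidation of simple and isoprenoid alkenes and bromoetherification / zinc elimination as an alkene-protecting sequence.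

**Step 12**
Reactants: 24 (1R,3R,4S,7E,11S,12S,15S)-11,12-epoxy-4-hydroxycembr-7-en-16,3-olide
Product: 25 (1R,3R,4S,6E,8R,11S,12S,15S)-11,12-epoxy-8-hydroperoxy-4-hydroxycembr-6-en-16,3-olide (target)
Conditions: O2, tetraphenylporphyrin (0.5 mol%), CH2Cl2, 0 °C, white LED, stopped at about 70% conversion, no reductive work-up
Reagents that add atoms: dioxygen, O=O
Why: Schenck ene reaction of photosensitised singlet oxygen: oxygen bonds to the more substituted C8 and takes an allylic hydrogen from C6 on the disubstituted (cis) side, moving the double bond to E-C6=C7; attack on the exposed face of the macrocyclic alkene is expected to set 8R, and the epoxide, lactone and alcohol are inert.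

**Compound list**
1 | (R)-(+)-limonene | CC1=CC[C@H](C(C)=C)CC1 | starting material
2 | (5R)-7,7-dimethoxy-5-(prop-1-en-2-yl)heptan-2-one | COC(OC)C[C@H](C(C)=C)CCC(C)=O | intermediate
3 | diethyl (5R)-7,7-dimethoxy-5-(prop-1-en-2-yl)hept-1-en-2-yl phosphate | COC(OC)C[C@H](C(C)=C)CCC(=C)OP(=O)(OCC)OCC | intermediate
4 | (5R)-7,7-dimethoxy-5-(prop-1-en-2-yl)hept-1-yne | COC(OC)C[C@H](C(C)=C)CCC#C | intermediate
5 | [(1E,5R)-7,7-dimethoxy-2-methyl-5-(prop-1-en-2-yl)hept-1-en-1-yl]dimethylalane | COC(OC)C[C@H](C(C)=C)CC/C(C)=C/[Al](C)C | intermediate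
6 | (1E,5R)-1-iodo-7,7-dimethoxy-2-methyl-5-(prop-1-en-2-yl)hept-1-ene | COC(OC)C[C@H](C(C)=C)CC/C(C)=C/I | intermediate
7 | 9-[(2RS,3R,6E)-3-(2,2-dimethoxyethyl)-7-iodo-2,6-dimethylhept-6-en-1-yl]-9-borabicyclo[3.3.1]nonane | COC(OC)C[C@H](C(C)CB1C2CCCC1CCC2)CC/C(C)=C/I | intermediate
8 | (2RS,3R,6E)-3-(2,2-dimethoxyethyl)-7-iodo-2,6-dimethylhept-6-en-1-ol (C2 epimers) | COC(OC)C[C@H](C(C)CO)CC/C(C)=C/I | intermediate
9 | (2RS,3R,6E)-3-(2,2-dimethoxyethyl)-7-iodo-2,6-dimethylhept-6-enoic acid | COC(OC)C[C@H](C(C)C(O)=O)CC/C(C)=C/I | intermediate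
10 | (2RS,3R,6E)-7-iodo-2,6-dimethyl-3-(2-oxoethyl)hept-6-enoic acid (open form shown; in equilibrium with the cyclic 6-hydroxy-lactone) | O=CC[C@H](C(C)C(O)=O)CC/C(C)=C/I | intermediate
11 | (2RS,3R,6E)-3-(3-ethoxy-2-hydroxybut-3-en-1-yl)-7-iodo-2,6-dimethylhept-6-enoic acid | C=C(OCC)C(O)C[C@H](C(C)C(O)=O)CC/C(C)=C/I | intermediate
12 | (4R)-6-acetyl-4-[(3E)-4-iodo-3-methylbut-3-en-1-yl]-3-methyloxan-2-one, mixture of C3 and C6 epimers | CC1C(=O)OC(C(C)=O)C[C@H]1CC/C(C)=C/I | intermediate
13 | (3S,4R,6R)-6-acetyl-4-[(3E)-4-iodo-3-methylbut-3-en-1-yl]-3-methyloxan-2-one (all-equatorial) | C[C@@H]1C(=O)O[C@@H](C(C)=O)C[C@H]1CC/C(C)=C/I | intermediate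
14 | 5-bromo-2-methylpent-2-ene | CC(C)=CCCBr | starting material
15 | (2E)-5-bromo-2-methylpent-2-en-1-ol | OC/C(C)=C/CCBr | intermediate
16 | (2E)-5-bromo-2-methylpent-2-enal | O=C/C(C)=C/CCBr | intermediate
17 | (3E)-6-bromo-3-methylhexa-1,3-diene | C=C/C(C)=C/CCBr | intermediate
18 | [(3E)-4-methylhexa-3,5-dien-1-yl]magnesium bromide | C=C/C(C)=C/CC[Mg]Br | intermediate
19 | (3S,4R,6R)-6-[(2S,5E)-2-hydroxy-6-methylocta-5,7-dien-2-yl]-4-[(3E)-4-iodo-3-methylbut-3-en-1-yl]-3-methyloxan-2-one | C[C@@H]1C(=O)O[C@@H]([C@@](C)(O)CC/C=C(C)/C=C)C[C@H]1CC/C(C)=C/I | intermediate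
20 | B-alkyl-9-BBN from 19 (boron on the terminal diene carbon C10; 7E alkene kept) | C[C@@H]1C(=O)O[C@@H]([C@@](C)(O)CC/C=C(C)/CCB2C3CCCC2CCC3)C[C@H]1CC/C(C)=C/I | intermediate
21 | (1R,3R,4S,7E,11E,15S)-4-hydroxycembra-7,11-dien-16,3-olide | C[C@@H]1C(=O)O[C@@H]2C[C@H]1CC/C(C)=C/CC/C(C)=C/CC[C@]2(C)O | intermediate
22 | (1R,3R,4S,11R,12S,15S)-7,11-dibromo-4,8-epoxy-12-hydroxycembran-16,3-olide (bromoether plus bromohydrin; anti adduct at C7/C8 from either face; the oxolane regioisomer with O on C7 and Br on C8 behaves the same) | C[C@@H]1C(=O)O[C@@H]2C[C@H]1CC[C@](C)(O)[C@H](Br)CCC(C)(O3)C(Br)CC[C@@]23C | intermediate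
23 | (1R,3R,4S,11S,12S,15S)-7-bromo-4,8:11,12-diepoxycembran-16,3-olide (epoxy bromoether; C7/C8 as in 22) | C[C@@H]1C(=O)O[C@@H]2C[C@H]1CC[C@]4(C)O[C@H]4CCC(C)(O3)C(Br)CC[C@@]23C | intermediate
24 | (1R,3R,4S,7E,11S,12S,15S)-11,12-epoxy-4-hydroxycembr-7-en-16,3-olide | C[C@@H]1C(=O)O[C@@H]2C[C@H]1CC[C@]3(C)O[C@H]3CC/C(C)=C/CC[C@]2(C)O | intermediate
25 | (1R,3R,4S,6E,8R,11S,12S,15S)-11,12-epoxy-8-hydroperoxy-4-hydroxycembr-6-en-16,3-olide (CNP0297487.3) | C[C@@H]1C(=O)O[C@@H]2C[C@H]1CC[C@]1(C)O[C@H]1CC[C@@](C)(OO)/C=C/C[C@]2(C)O | target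

**Step count and risks**
Total step count: 12 (steps 1–12). Longest linear sequence: 10 (steps 1–6 and 9–12, from 1).

Most likely to fail, first: step 11, the proposed new electrochemical epoxidation. The masking of C7=C8 may be incomplete, the lactone may open under the cathodic base, and the facial sense at C11=C12 rests on substrate control that cannot be predicted with confidence. The fallback uses known, stepwise reagent chemistry instead of electrolysis and sets out from 21. N-Bromosuccinimide with NaHCO3 in CH2Cl2 at 0 °C gives the cyclic bromoether F1. A second equivalent of N-bromosuccinimide in THF/H2O gives the bromohydrin 22, K2CO3 in MeOH closes it to 23, and Zn in EtOH unmasks the alkene, so the sequence comes back to the route at 24. If the halohydrin course oxygenates the wrong face, mCPBA on the bromoether F1 delivers oxygen to the other face before the same zinc step.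

Second: step 12, the Schenck ene reaction. Hydrogen abstraction from the C19 methyl (giving the C7 hydroperoxide with an exocyclic alkene) competes, typically at a similar rate in acyclic models, and the C8 configuration depends on which face of the macrocyclic alkene is exposed.

Third: step 10, the macrocyclisation. Oligomerisation, protodeboronation or opening of the lactone by the aqueous base can cut the yield. The fallback closes the ring at a different bond by metathesis and sets out from 13. B-alkyl Suzuki–Miyaura coupling of the vinyl iodide with the 9-BBN adduct of isoprene (PdCl2(dppf), AsPh3, Cs2CO3, DMF/H2O) gives the isopentenyl lactone F2. But-3-enylmagnesium bromide with CeCl3 at −78 °C (same Felkin–Anh course as step 9) gives the diene alcohol F3. Ring-closing metathesis with second-generation Grubbs catalyst, RuCl2(H2IMes)(PCy3)(=CHPh), in toluene at 80 °C and 1 mM forms the trisubstituted C7=C8 alkene and comes back to the route at 21; an E/Z separation may be needed.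

**Further compounds**
F1 | step 11 | (1R,3R,4S,11E,15S)-7-bromo-4,8-epoxycembr-11-en-16,3-olide (cyclic bromoether, anti adduct at C7/C8) | C[C@@H]1C(=O)O[C@@H]2C[C@H]1CC/C(C)=C/CCC(C)(O3)C(Br)CC[C@@]23C
F2 | step 10 | (3S,4R,6R)-6-acetyl-4-[(3E)-3,7-dimethylocta-3,7-dien-1-yl]-3-methyloxan-2-one | C[C@@H]1C(=O)O[C@@H](C(C)=O)C[C@H]1CC/C(C)=C/CCC(C)=C
F3 | step 10 | (3S,4R,6R)-4-[(3E)-3,7-dimethylocta-3,7-dien-1-yl]-6-[(2S)-2-hydroxyhex-5-en-2-yl]-3-methyloxan-2-one | C[C@@H]1C(=O)O[C@@H]([C@@](C)(O)CCC=C)C[C@H]1CC/C(C)=C/CCC(C)=C
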